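**Plan**
Retrosynthesis: the C4 ketone is taken back to the C3=C4 alkene of a flav-3-ene ketal; the ketal bond O1–C2 is cut to a benzofuran-3-yl(2-hydroxyaryl)carbinol; C4–C4a is cut (aldehyde + lithiated ring A phenol); the furan ring is cut at O–C7' and C8'–C3 into a flavan 7',8'-aryne and the iodonium ylide of a β-keto ester; the flavan is cut at O1'–C2' and at the chalcone C=C.
Enabling feature: the five-membered ring O–C7'–C8'–C3–C2 sits on the ortho carbons C7'/C8' of flavan ring A, and the ring oxygen O1' on C8a' next to C8' polarises a 7',8'-aryne. C3 lies between C2 (ketone level) and C4 (carboxyl level), so C3, like C8' a natural nucleophile, can be reversed in polarity as an iodonium ylide carbon while the C2 enolate oxygen stays nucleophilic.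
Forward order: chromane ring (Mitsunobu) → ortho-silylaryl triflate → furan ring by aryne/ylide annulation → ring A joined at C4 → pyran (ketal) ring by dearomatising cyclisation → C4 carbonyl → debenzylation.
Stereochemistry: C2' from Noyori–Ikariya transfer hydrogenation followed by Mitsunobu inversion; C2 from a chiral phosphoric acid in the ketal-forming step; C3 from syn-hydroboration and the strain-free cis ring fusion.
Locants: upper unit numbered as a flavanone (O1, C2, C3, C4, ring A, ring B on C2), flavan unit primed; the target is (2S,3S,2'R).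
Key step: step 12

Assumption: at the ketone oxidation level the 3-aroylbenzofuran isomer is taken to be more stable than the target ketal, so the ketal ring is closed at the carbinol level (driven by loss of water) and the C4 carbonyl is installed afterwards; compounds 1, 4 and 16 are taken as commercial.

Step 1
Reactants: 1 2,4,6-trihydroxybenzaldehyde
Product: 2 2,6-dihydroxy-4-(methoxymethoxy)benzaldehyde
Conditions: MOMCl (1.0 equiv), i-Pr2NEt, CH2Cl2/THF, −20 to 0 °C
Reagents that add atoms: chloromethyl methyl ether (MOMCl), COCCl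
Why: The 4-hydroxyl, para to the formyl group and not held in a hydrogen bond, is the most acidic and most nucleophilic phenol, so one equivalent of MOMCl should etherify it selectively (Williamson-type O-alkylation).

Step 2
Reactants: 2 2,6-dihydroxy-4-(methoxymethoxy)benzaldehyde
Product: 3 2-(benzyloxy)-6-hydroxy-4-(methoxymethoxy)benzaldehyde
Conditions: BnBr (1.05 equiv), K2CO3, acetone, 50 °C
Reagents that add atoms: benzyl bromide, BrCc1ccccc1
Why: Williamson etherification of one of the two equivalent ortho-hydroxyls should stop there, because the remaining hydroxyl is locked in a strong hydrogen bond to the formyl oxygen.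

Step 3
Reactants: 3 2-(benzyloxy)-6-hydroxy-4-(methoxymethoxy)benzaldehyde; 4 1-[4-(benzyloxy)phenyl]ethan-1-one
Product: 5 (E)-3-[2-(benzyloxy)-6-hydroxy-4-(methoxymethoxy)phenyl]-1-[4-(benzyloxy)phenyl]prop-2-en-1-one
Conditions: KOH (aq.), EtOH, rt
Reagents that add atoms: none
Why: Claisen–Schmidt condensation of the methyl ketone enolate with the aldehyde and E1cB dehydration should give the (E)-enone, MOM and benzyl ethers being inert to hydroxide.

Step 4
Reactants: 5 (E)-3-[2-(benzyloxy)-6-hydroxy-4-(methoxymethoxy)phenyl]-1-[4-(benzyloxy)phenyl]prop-2-en-1-one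
Product: 7 3-(benzyloxy)-2-[(3S)-3-[4-(benzyloxy)phenyl]-3-hydroxypropyl]-5-(methoxymethoxy)phenol, via saturated ketone 6 (not isolated)
Conditions: RuCl[(S,S)-TsDPEN](p-cymene) (2 mol%), HCO2H/Et3N (5:2), EtOAc, 40 °C
Reagents that add atoms: none
Why: Noyori–Ikariya transfer hydrogenation should first reduce the polarised chalcone C=C and then the aryl ketone through the six-membered outer-sphere transition state, the (S,S)-ligand setting the (S)-carbinol while benzyl ethers, MOM and the phenol are untouched.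

Step 5
Reactants: 7 3-(benzyloxy)-2-[(3S)-3-[4-(benzyloxy)phenyl]-3-hydroxypropyl]-5-(methoxymethoxy)phenol
Product: 8 (2R)-5-(benzyloxy)-2-[4-(benzyloxy)phenyl]-7-(methoxymethoxy)chromane
Conditions: PPh3, DIAD, THF, −20 to 0 °C
Reagents that add atoms: none
Why: Intramolecular Mitsunobu etherification (6-exo-tet) should displace the benzylic oxyphosphonium by the phenol with inversion, turning the (S)-carbinol into the (2R)-chromane; low temperature limits ionisation of the electron-rich benzylic centre.

Step 6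
Reactants: 8 (2R)-5-(benzyloxy)-2-[4-(benzyloxy)phenyl]-7-(methoxymethoxy)chromane
Product: 9 (2R)-5-(benzyloxy)-2-[4-(benzyloxy)phenyl]-8-bromo-7-(methoxymethoxy)chromane
Conditions: NBS, CH2Cl2, −78 to −20 °C
Reagents that add atoms: N-bromosuccinimide, O=C1CCC(=O)N1Br
Why: Electrophilic bromination of 5,7-dialkoxyflavans with NBS at low temperature is known to go to C8, between O1 and the 7-oxygen, in preference to C6 next to the 5-benzyloxy group.

Step 7
Reactants: 9 (2R)-5-(benzyloxy)-2-[4-(benzyloxy)phenyl]-8-bromo-7-(methoxymethoxy)chromane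
Product: 10 (2R)-5-(benzyloxy)-2-[4-(benzyloxy)phenyl]-8-bromochroman-7-ol
Conditions: ZnBr2, n-PrSH, CH2Cl2, rt
Reagents that add atoms: none
Why: Lewis-acid-assisted transfer of the methoxymethyl group to the thiol should cleave the MOM ether while benzyl ethers, the aryl bromide and the benzylic C2–O bond stay intact.

Step 8
Reactants: 10 (2R)-5-(benzyloxy)-2-[4-(benzyloxy)phenyl]-8-bromochroman-7-ol
Product: 13 (2R)-5-(benzyloxy)-2-[4-(benzyloxy)phenyl]-8-(trimethylsilyl)chroman-7-yl trifluoromethanesulfonate, via aryl silyl ether 11 (not isolated), via lithium C-silyl phenoxide 12 (not isolated)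
Conditions: HMDS, THF, 65 °C, evaporate; n-BuLi (1.05 equiv), THF, −78 °C; Tf2O, −78 to 0 °C
Reagents that add atoms: hexamethyldisilazane, C[Si](C)(C)N[Si](C)(C)C; trifluoromethanesulfonic anhydride, O=S(=O)(OS(=O)(=O)C(F)(F)F)C(F)(F)F
Why: O-silylation, bromine–lithium exchange and 1,3-O-to-C silyl migration (retro-Brook rearrangement) should place the silyl group on C8 and free the 7-phenoxide for triflation, the standard route to ortho-silylaryl triflates.

Step 9
Reactants: 4 1-[4-(benzyloxy)phenyl]ethan-1-one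
Product: 14 ethyl 3-[4-(benzyloxy)phenyl]-3-oxopropanoate
Conditions: NaH (2.2 equiv), (EtO)2CO, THF, reflux; AcOH quench
Reagents that add atoms: diethyl carbonate, CCOC(=O)OCC
Why: Claisen-type C-acylation of the ketone enolate with diethyl carbonate is driven by formation of the stabilised β-keto ester enolate.

Step 10
Reactants: 14 ethyl 3-[4-(benzyloxy)phenyl]-3-oxopropanoate
Product: 15 ethyl 3-[4-(benzyloxy)phenyl]-3-oxo-2-(phenyl-λ3-iodanylidene)propanoate
Conditions: PhI(OAc)2, KOH, MeOH, −10 °C; used promptly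
Reagents that add atoms: (diacetoxyiodo)benzene, CC(=O)OI(OC(C)=O)c1ccccc1
Why: The β-keto ester enolate should attack the trivalent iodine of PhI(OAc)2 and lose two acetates to give the stabilised iodonium ylide, the standard preparation of such ylides.

Step 11
Reactants: 16 3,5-bis(benzyloxy)phenol
Product: 17 3,5-bis(benzyloxy)-2-bromophenol
Conditions: NBS, CH2Cl2, −78 °C
Reagents that add atoms: N-bromosuccinimide, O=C1CCC(=O)N1Br
Why: Electrophilic bromination of 3,5-dialkoxyphenols with NBS at low temperature goes mainly ortho to the hydroxyl, as known for the dimethoxy analogue.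

Step 12
Reactants: 13 (2R)-5-(benzyloxy)-2-[4-(benzyloxy)phenyl]-8-(trimethylsilyl)chroman-7-yl trifluoromethanesulfonate; 15 ethyl 3-[4-(benzyloxy)phenyl]-3-oxo-2-(phenyl-λ3-iodanylidene)propanoate
Product: 19 ethyl (2R)-5-(benzyloxy)-2,8-bis[4-(benzyloxy)phenyl]-3,4-dihydro-2H-furo[2,3-h]chromene-9-carboxylate, via 7,8-aryne 18 (not isolated)
Conditions: CsF (3 equiv), 15 (2 equiv), MeCN/toluene, rt
Reagents that add atoms: none
Why: Fluoride desilylates 13 and expels triflate to give aryne 18; the ketone-derived enolate oxygen of ylide 15 adds to C7', the aryne carbon remote from O1', so that the carbanion develops at C8' next to that inductively withdrawing ring oxygen (the 3-alkoxyaryne rule). The C8' carbanion then attacks the trivalent iodine centre and ligand coupling with loss of iodobenzene forges C8'–C3, uniting two carbons that are both natural nucleophiles because the ylide has reversed the polarity of C3. The closest known reaction type is the CsF-mediated formal [3+2] annulation of arynes with iodonium ylides of 1,3-dicarbonyl compounds to give 3-acyl- and 3-alkoxycarbonyl-benzofurans. The furan ring closes by C–C bond formation onto the vinylic iodonium carbon, formally a 5-endo closure that becomes feasible by passing through a six-membered iodane and reductive elimination. No stereocenter is created and C2' is untouched under the neutral fluoride conditions. The step needs regioselectivity (O on C7', C on C8'), secured by O1' on C8a', and chemoselectivity between the two ylide oxygens, secured by the much lower nucleophilicity of the ester carbonyl.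

Step 13
Reactants: 19 ethyl (2R)-5-(benzyloxy)-2,8-bis[4-(benzyloxy)phenyl]-3,4-dihydro-2H-furo[2,3-h]chromene-9-carboxylate
Product: 20 [(2R)-5-(benzyloxy)-2,8-bis[4-(benzyloxy)phenyl]-3,4-dihydro-2H-furo[2,3-h]chromen-9-yl]methanol
Conditions: LiAlH4, THF, 0 °C
Reagents that add atoms: none
Why: Hydride reduction of the ester to the primary alcohol should leave the ethers and the benzofuran untouched.

Step 14
Reactants: 20 [(2R)-5-(benzyloxy)-2,8-bis[4-(benzyloxy)phenyl]-3,4-dihydro-2H-furo[2,3-h]chromen-9-yl]methanol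
Product: 21 (2R)-5-(benzyloxy)-2,8-bis[4-(benzyloxy)phenyl]-3,4-dihydro-2H-furo[2,3-h]chromene-9-carbaldehyde
Conditions: MnO2, CH2Cl2, rt
Reagents that add atoms: none
Why: MnO2 should oxidise the activated heteroaryl-methanol selectively to the aldehyde without over-oxidation.

Step 15
Reactants: 17 3,5-bis(benzyloxy)-2-bromophenol; 21 (2R)-5-(benzyloxy)-2,8-bis[4-(benzyloxy)phenyl]-3,4-dihydro-2H-furo[2,3-h]chromene-9-carbaldehyde
Product: 23 3,5-bis(benzyloxy)-2-{[(2R)-5-(benzyloxy)-2,8-bis[4-(benzyloxy)phenyl]-3,4-dihydro-2H-furo[2,3-h]chromen-9-yl](hydroxy)methyl}phenol (both carbinol epimers), via dilithiated phenoxide 22 (not isolated)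
Conditions: 17, n-BuLi (2.1 equiv), THF, −78 °C; then 21, −78 °C; sat. aq NH4Cl at −78 °C
Reagents that add atoms: none
Why: Deprotonation and bromine–lithium exchange should give the ortho-lithiated lithium phenoxide, which adds 1,2 to the aldehyde; the cold neutral quench preserves the ionisation-prone carbinol, whose configuration is irrelevant because that carbon becomes sp2 in step 16.

Step 16
Reactants: 23 3,5-bis(benzyloxy)-2-{[(2R)-5-(benzyloxy)-2,8-bis[4-(benzyloxy)phenyl]-3,4-dihydro-2H-furo[2,3-h]chromen-9-yl](hydroxy)methyl}phenol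
Product: 25 (2S,2'R)-penta-O-benzyl flav-3-ene ketal, via ortho-quinone methide 24 (not isolated)
Conditions: (R)-TRIP (10 mol%), 4 Å molecular sieves, toluene (0.01 M), −40 °C; Et3N quench
Reagents that add atoms: none
Why: Proposed new method: the chiral phosphoric acid should ionise the doubly activated carbinol to a hydrogen-bonded ortho-quinone methide/phosphate pair (24) whose ring A oxygen closes onto benzofuran C2 (oxa-6π electrocyclisation or ion-pair collapse) to give the 2H-chromene ketal; the loss of furan aromaticity is paid for by loss of water and re-aromatisation of ring A, which is why the closure is run at the carbinol and not the ketone level; the phosphate bound to the ring A oxygen differentiates the two faces of C2 while the remote C2' centre exerts no bias, so the (R)-catalyst (its antipode if the sense proves opposite) should set C2 as S under kinetic control at low temperature; the closest known reaction type is the chiral phosphoric acid or N-triflylphosphoramide catalysed dehydrative cyclisation of ortho-hydroxyaryl allylic alcohols to 2H-chromenes through ortho-quinone methides or contact ion pairs, not yet shown with a benzofuran C2=C3 bond as the alkene.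

Step 17
Reactants: 25 (2S,2'R)-penta-O-benzyl flav-3-ene ketal
Product: 27 (2S,3S,4S,2'R)-penta-O-benzyl 4-hydroxy ketal, via 4-boryl adduct 26 (not isolated)
Conditions: BH3·THF, THF, 0 °C to rt; then NaOH, H2O2, 0 °C
Reagents that add atoms: hydrogen peroxide, OO
Why: Hydroboration–oxidation should put boron on the less substituted C4 and hydrogen on C3 in a syn fashion, hydrogen being delivered cis to the 2-aryl group because only the cis-fused benzofuran–pyran junction is strain-free; a trans-fused epimer, if formed, would converge to the cis ketone by enolisation after step 18.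

Step 18
Reactants: 27 (2S,3S,4S,2'R)-penta-O-benzyl 4-hydroxy ketal
Product: 28 (2S,3S,2'R)-penta-O-benzyl ether of the target
Conditions: DMP, NaHCO3, CH2Cl2, 0 °C
Reagents that add atoms: none
Why: Dess–Martin oxidation of the secondary benzylic alcohol under buffered, non-basic conditions should give the ketone without β-elimination of the aryloxy groups, leaving C3–H cis to the 2-aryl group.

Step 19
Reactants: 28 (2S,3S,2'R)-penta-O-benzyl ether of the target
Product: 29 (2S,3S,2'R)-target CNP0179743.1
Conditions: H2 (1 atm), Pd(OH)2/C, EtOAc/MeOH, rt, short reaction time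
Reagents that add atoms: none
Why: Hydrogenolysis of the five benzyl ethers under neutral conditions should leave the diaryl ketal, the hydrogen-bonded aryl ketone and the chromane C–O bond intact, as in syntheses of related A-type ketals.

**Compound list**
1 | 2,4,6-trihydroxybenzaldehyde | O=Cc1c(O)cc(O)cc1O | starting material
2 | 2,6-dihydroxy-4-(methoxymethoxy)benzaldehyde | O=Cc1c(O)cc(OCOC)cc1O | intermediate
3 | 2-(benzyloxy)-6-hydroxy-4-(methoxymethoxy)benzaldehyde | O=Cc1c(O)cc(OCOC)cc1OCc1ccccc1 | intermediate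
4 | 1-[4-(benzyloxy)phenyl]ethan-1-one | CC(=O)c1ccc(OCc2ccccc2)cc1 | starting material
5 | (E)-3-[2-(benzyloxy)-6-hydroxy-4-(methoxymethoxy)phenyl]-1-[4-(benzyloxy)phenyl]prop-2-en-1-one | O=C(/C=C/c1c(O)cc(OCOC)cc1OCc1ccccc1)c1ccc(OCc2ccccc2)cc1 | intermediate
6 | 3-[2-(benzyloxy)-6-hydroxy-4-(methoxymethoxy)phenyl]-1-[4-(benzyloxy)phenyl]propan-1-one (saturated ketone, not isolated) | O=C(CCc1c(O)cc(OCOC)cc1OCc1ccccc1)c1ccc(OCc2ccccc2)cc1 | intermediate
7 | 3-(benzyloxy)-2-[(3S)-3-[4-(benzyloxy)phenyl]-3-hydroxypropyl]-5-(methoxymethoxy)phenol | O[C@H](c1ccc(OCc2ccccc2)cc1)CCc1c(O)cc(OCOC)cc1OCc1ccccc1 | intermediate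
8 | (2R)-5-(benzyloxy)-2-[4-(benzyloxy)phenyl]-7-(methoxymethoxy)chromane | COCOc1cc(OCc2ccccc2)c2c(c1)O[C@@H](c1ccc(OCc3ccccc3)cc1)CC2 | intermediate
9 | (2R)-5-(benzyloxy)-2-[4-(benzyloxy)phenyl]-8-bromo-7-(methoxymethoxy)chromane | COCOc1cc(OCc2ccccc2)c2c(c1Br)O[C@@H](c1ccc(OCc3ccccc3)cc1)CC2 | intermediate
10 | (2R)-5-(benzyloxy)-2-[4-(benzyloxy)phenyl]-8-bromochroman-7-ol | Oc1cc(OCc2ccccc2)c2c(c1Br)O[C@@H](c1ccc(OCc3ccccc3)cc1)CC2 | intermediate
11 | {[(2R)-5-(benzyloxy)-2-[4-(benzyloxy)phenyl]-8-bromochroman-7-yl]oxy}trimethylsilane (aryl silyl ether, not isolated) | C[Si](C)(C)Oc1cc(OCc2ccccc2)c2c(c1Br)O[C@@H](c1ccc(OCc3ccccc3)cc1)CC2 | intermediate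
12 | lithium (2R)-5-(benzyloxy)-2-[4-(benzyloxy)phenyl]-8-(trimethylsilyl)chroman-7-olate (not isolated) | [Li+].[O-]c1cc(OCc2ccccc2)c2c(c1[Si](C)(C)C)O[C@@H](c1ccc(OCc3ccccc3)cc1)CC2 | intermediate
13 | (2R)-5-(benzyloxy)-2-[4-(benzyloxy)phenyl]-8-(trimethylsilyl)chroman-7-yl trifluoromethanesulfonate | C[Si](C)(C)c1c(OS(=O)(=O)C(F)(F)F)cc(OCc2ccccc2)c2c1O[C@@H](c1ccc(OCc3ccccc3)cc1)CC2 | intermediate
14 | ethyl 3-[4-(benzyloxy)phenyl]-3-oxopropanoate | CCOC(=O)CC(=O)c1ccc(OCc2ccccc2)cc1 | intermediate
15 | ethyl 3-[4-(benzyloxy)phenyl]-3-oxo-2-(phenyl-λ3-iodanylidene)propanoate (iodonium ylide) | CCOC(=O)[C-]([I+]c1ccccc1)C(=O)c1ccc(OCc2ccccc2)cc1 | intermediate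
16 | 3,5-bis(benzyloxy)phenol | Oc1cc(OCc2ccccc2)cc(OCc2ccccc2)c1 | starting material
17 | 3,5-bis(benzyloxy)-2-bromophenol | Oc1cc(OCc2ccccc2)cc(OCc2ccccc2)c1Br | intermediate
18 | (2R)-5-(benzyloxy)-2-[4-(benzyloxy)phenyl]-7,8-didehydrochromane (7,8-aryne, not isolated) | C1#CC2=C(CC[C@H](c3ccc(OCc4ccccc4)cc3)O2)C(OCc2ccccc2)=C1 | intermediate
19 | ethyl (2R)-5-(benzyloxy)-2,8-bis[4-(benzyloxy)phenyl]-3,4-dihydro-2H-furo[2,3-h]chromene-9-carboxylate | CCOC(=O)c1c(-c2ccc(OCc3ccccc3)cc2)oc2cc(OCc3ccccc3)c3c(c12)O[C@@H](c1ccc(OCc2ccccc2)cc1)CC3 | intermediate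
20 | [(2R)-5-(benzyloxy)-2,8-bis[4-(benzyloxy)phenyl]-3,4-dihydro-2H-furo[2,3-h]chromen-9-yl]methanol | OCc1c(-c2ccc(OCc3ccccc3)cc2)oc2cc(OCc3ccccc3)c3c(c12)O[C@@H](c1ccc(OCc2ccccc2)cc1)CC3 | intermediate
21 | (2R)-5-(benzyloxy)-2,8-bis[4-(benzyloxy)phenyl]-3,4-dihydro-2H-furo[2,3-h]chromene-9-carbaldehyde | O=Cc1c(-c2ccc(OCc3ccccc3)cc2)oc2cc(OCc3ccccc3)c3c(c12)O[C@@H](c1ccc(OCc2ccccc2)cc1)CC3 | intermediate
22 | lithium 3,5-bis(benzyloxy)-2-lithiophenolate (dilithiated phenoxide, not isolated) | [Li]Oc1cc(OCc2ccccc2)cc(OCc2ccccc2)c1[Li] | intermediate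
23 | 3,5-bis(benzyloxy)-2-{[(2R)-5-(benzyloxy)-2,8-bis[4-(benzyloxy)phenyl]-3,4-dihydro-2H-furo[2,3-h]chromen-9-yl](hydroxy)methyl}phenol (both carbinol epimers) | OC(c1c(O)cc(OCc2ccccc2)cc1OCc1ccccc1)c1c(-c2ccc(OCc3ccccc3)cc2)oc2cc(OCc3ccccc3)c3c(c12)O[C@@H](c1ccc(OCc2ccccc2)cc1)CC3 | intermediate
24 | (6Z)-3,5-bis(benzyloxy)-6-{[(2R)-5-(benzyloxy)-2,8-bis[4-(benzyloxy)phenyl]-3,4-dihydro-2H-furo[2,3-h]chromen-9-yl]methylidene}cyclohexa-2,4-dien-1-one (ortho-quinone methide, not isolated) | O=C1C=C(OCc2ccccc2)C=C(OCc2ccccc2)/C1=C/c1c(-c2ccc(OCc3ccccc3)cc2)oc2cc(OCc3ccccc3)c3c(c12)O[C@@H](c1ccc(OCc2ccccc2)cc1)CC3 | intermediate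
25 | (2S,2'R)-penta-O-benzyl flav-3-ene ketal: 5,7-bis(benzyloxy)-2-[4-(benzyloxy)phenyl]-2H-chromene whose C2 is bonded through oxygen to C7' and whose C3 is bonded to C8' of (2'R)-5'-(benzyloxy)-2'-[4-(benzyloxy)phenyl]chromane | C1c2c(OCc3ccccc3)cc(OCc3ccccc3)cc2O[C@@]2(c3ccc(OCc4ccccc4)cc3)Oc3cc(OCc4ccccc4)c4c(c3C=12)O[C@@H](c1ccc(OCc2ccccc2)cc1)CC4 | intermediate
26 | 4-boryl adduct of 25 (BH2 on C4 and H on C3 on the same face; 3-H cis to the 2-aryl group; not isolated) | B[C@@H]1c2c(OCc3ccccc3)cc(OCc3ccccc3)cc2O[C@@]2(c3ccc(OCc4ccccc4)cc3)Oc3cc(OCc4ccccc4)c4c(c3[C@@H]12)O[C@@H](c1ccc(OCc2ccccc2)cc1)CC4 | intermediate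
27 | (2S,3S,4S,2'R)-penta-O-benzyl 4-hydroxy ketal (chroman-4-ol corresponding to 28; 3-H cis to the 2-aryl group; 4-OH cis to 3-H) | O[C@@H]1c2c(OCc3ccccc3)cc(OCc3ccccc3)cc2O[C@@]2(c3ccc(OCc4ccccc4)cc3)Oc3cc(OCc4ccccc4)c4c(c3[C@@H]12)O[C@@H](c1ccc(OCc2ccccc2)cc1)CC4 | intermediate
28 | (2S,3S,2'R)-penta-O-benzyl ether of the target | O=C1c2c(OCc3ccccc3)cc(OCc3ccccc3)cc2O[C@@]2(c3ccc(OCc4ccccc4)cc3)Oc3cc(OCc4ccccc4)c4c(c3[C@@H]12)O[C@@H](c1ccc(OCc2ccccc2)cc1)CC4 | intermediate
29 | (2S,3S,2'R)-target CNP0179743.1: 5,7-dihydroxy-2-(4-hydroxyphenyl)chroman-4-one whose C2 is bonded through oxygen to C7' and whose C3 is bonded to C8' of (2'R)-5'-hydroxy-2'-(4-hydroxyphenyl)chromane, cis-fused | O=C1c2c(O)cc(O)cc2O[C@@]2(c3ccc(O)cc3)Oc3cc(O)c4c(c3[C@@H]12)O[C@@H](c1ccc(O)cc1)CC4 | target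

**Step count**
Total steps: 19. Longest linear sequence: 16 (steps 1–8, then 12–19); steps 9–10 and step 11 are side branches.

**Three steps most likely to fail**

Risk 1, step 16 (Proposed new method). The cation may be captured intermolecularly by electron-rich arenes faster than the dearomatising ring closure occurs, or the ketal may re-ionise under the acid and lose catalyst control at C2. The fallback sets out from carbinol 23 and draws on classical flavylium chemistry. Dry HCl in EtOAc should convert 23, pulled by formation of the aromatic benzopyrylium ion, into the 3-aryl-flavylium chloride F1, in which the C2–O7' bond is open and the 7'-phenol is free. Buffering with NaOAc in CH2Cl2/MeCN should let the 7'-phenol add to C2 of the flavylium ion (5-exo-trig, the A-type ketal-forming event), giving 25 together with its ketal epimer F2. The epimers are separated by preparative HPLC on a chiral stationary phase, and F2 is returned to F1 with HCl and recycled. The route is rejoined at 25.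

Risk 2, step 12. Aryne generation at the hindered, electron-rich ring may be slow relative to thermal decay of the β-keto ester ylide, or addition may occur with the reverse orientation. The fallback sets out from 13. Ipso-iododesilylation with ICl (CH2Cl2, −78 °C) should give (2R)-5-(benzyloxy)-2-[4-(benzyloxy)phenyl]-8-iodochroman-7-yl trifluoromethanesulfonate F3. A palladium-catalysed domino reaction with β-keto ester 14 (Pd2(dba)3, Xantphos, K3PO4, toluene, 100 °C) should then α-arylate at the C–I bond and close the C–O bond onto the triflate by intramolecular enolate O-arylation. This is analogous to the copper-catalysed domino coupling of 1-bromo-2-iodoarenes with β-keto esters; the same two bonds are formed, with regiochemistry fixed by the order of halide reactivity. The route is rejoined at 19.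

Risk 3, step 17. Borane may open or reduce the ionisable ketal as a Lewis acid, or hydride may be delivered to the face that gives the strained trans-fused junction. The fallback sets out from 25. Dihydroxylation (OsO4 cat., NMO, acetone/H2O) should give the cis-3,4-diol F4. Dess–Martin oxidation of its secondary benzylic hydroxyl should give the 3-hydroxy-4-ketone F5. Reductive cleavage of the tertiary α-hydroxyl with SmI2/MeOH in THF at −78 °C (ketyl, then samarium enolate, protonated in situ to the cis-fused ketone) should give 28. The route is rejoined at 28.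

**Further compounds**
F1 | step 16 | 5,7-bis(benzyloxy)-2-[4-(benzyloxy)phenyl]-3-[(2R)-5-(benzyloxy)-2-[4-(benzyloxy)phenyl]-7-hydroxychroman-8-yl]chromenylium chloride | [Cl-].Oc1cc(OCc2ccccc2)c2c(c1-c1cc3c(OCc4ccccc4)cc(OCc4ccccc4)cc3[o+]c1-c1ccc(OCc3ccccc3)cc1)O[C@@H](c1ccc(OCc3ccccc3)cc1)CC2
F2 | step 16 | (2R,2'R)-penta-O-benzyl flav-3-ene ketal (epimer of 25 at the ketal carbon) | C1c2c(OCc3ccccc3)cc(OCc3ccccc3)cc2O[C@]2(c3ccc(OCc4ccccc4)cc3)Oc3cc(OCc4ccccc4)c4c(c3C=12)O[C@@H](c1ccc(OCc2ccccc2)cc1)CC4
F3 | step 12 | (2R)-5-(benzyloxy)-2-[4-(benzyloxy)phenyl]-8-iodochroman-7-yl trifluoromethanesulfonate | O=S(=O)(Oc1cc(OCc2ccccc2)c2c(c1I)O[C@@H](c1ccc(OCc3ccccc3)cc1)CC2)C(F)(F)F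
F4 | step 17 | cis-3,4-diol of 25 (both hydroxyls on the face of the 2-aryl group; 2S,2'R) | O[C@@H]1c2c(OCc3ccccc3)cc(OCc3ccccc3)cc2O[C@@]2(c3ccc(OCc4ccccc4)cc3)Oc3cc(OCc4ccccc4)c4c(c3[C@@]12O)O[C@@H](c1ccc(OCc2ccccc2)cc1)CC4
F5 | step 17 | 3-hydroxy derivative of 28 (3-OH cis to the 2-aryl group; 2R,2'R) | O=C1c2c(OCc3ccccc3)cc(OCc3ccccc3)cc2O[C@@]2(c3ccc(OCc4ccccc4)cc3)Oc3cc(OCc4ccccc4)c4c(c3[C@@]12O)O[C@@H](c1ccc(OCc2ccccc2)cc1)CC4
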